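## Analysis of the target

The target is an isoflavone: a 7-hydroxy-4H-chromen-4-one (ring A fused to pyranone ring C) whose C3 carries ring B, a pentasubstituted phloroglucinol-type benzene ring (C1' to C6'). In ring B, C1' (bonded to C3) lies between two free hydroxyls at C2' and C6'. C3' carries the prenyl group between the 2'-OH and the 4'-OMe, and C5' is the only ring CH. There is no stereocentre and no stereogenic double bond, so every selectivity problem is one of regiochemistry or chemoselectivity.

Sensitive groups are:
- the ortho-prenylphenol (acid closes it to a 2,2-dimethylchroman, oxidants and electrophiles attack the alkene, hydrogenolysis is excluded);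
- chromone C2 (a Michael acceptor that nucleophiles and strong bases open);
- the phenols flanking C1' (under base a phenoxide can add to C2 and isomerise the isoflavone to a 3-aroylbenzofuran).

The synthesis is hard for two reasons. The C3–C1' bond has two ortho oxygens, so a cross-coupling there is hindered and the matching boron reagents protodeboronate. Ring B also needs three differentiated oxygens and exactly one C-prenyl group next to a free phenol, which late prenylation of a triphenol does not deliver cleanly.

The feature the route uses: around ring B the oxygen-bearing carbons (C2', C4', C6') alternate with the carbon- or hydrogen-bearing ones (C1', C3', C5'). A vinylketene (C2'–C3'–C4'–C5') and a siloxyalkyne (C1'–C6') produce exactly this pattern in one thermal benzannulation, each substituent being placed by the polarity of the two partners.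

## Retrosynthetic reasoning

**20 back to 19.** Only the two O–Si bonds at O7 and O6' are cut. Both phenols are masked by the same fluoride-labile group, so the last step needs neither acid (prenyl/2'-OH cyclisation) nor strong base (chromone opening).

**19 back to 8 and 14 (key disconnection).** Three bonds of ring B are cut: C1'–C2', C5'–C6' and C2'–C3'. The two-carbon unit C1'–C6' becomes the triple bond of siloxyalkyne 8 (C1' carries the chromone, C6' the silyloxy group). The four-carbon unit C2'–C3'–C4'–C5' becomes vinylketene 15, stored as its valence isomer, cyclobutenone 14 (carbonyl carbon = C2', C4 with prenyl = C3', C3 with OMe = C4', C2–H = C5'). The cut is made here because: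
- the hindered C3–C1' bond is then never made by coupling; it is the unhindered sp–sp2 bond of 8;
- the prenyl group, the methoxy group and the free 2'-OH (the former ketene oxygen) arrive in place and already differentiated.

The forward reaction must open 14 to 15, add 15 to 8 with the right orientation (16), reopen (17), close the six-membered ring (18) and aromatise.

**14 back to 13 and 10; 13 back to 11; 10 back to 9.** The cyclobutenone is cut at C1–C2 and C3–C4 into aldoketene 13 and methoxyethyne 10. The ketene [2+2] cycloaddition places the alkyl group at C4 and the methoxy group at C3 by polarity. Ketene 13 comes from acid 11 through chloride 12, and 10 from acetal 9 by elimination.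

**8 back to 7, 6, 4, 3, 2 and 1.** The usual entries to siloxyalkynes pass through lithium ynolates made with organolithium or peroxide reagents, which the chromone would not survive. The C≡C–O unit is therefore unmasked under neutral conditions from α-silyl diazo ketone 7 by carbene rearrangement. Compound 7 comes from diazo ketone 6 by C-silylation, and 6 from acid 4 through chloride 5. Acid 4 is the oxidation product of aldehyde 3, the silyl ether of 2. Aldehyde 2 is cut at C2–C3, C3–CHO and O1–C2 into 1 and two formyl equivalents (Vilsmeier–Haack reaction), which builds ring C in one step.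

## Alternatives that were turned down

**Alternative 1:** (textbook) cut the C3–C1' bond as a Suzuki–Miyaura coupling.
- Forward: 3-iodo-7-(methoxymethoxy)-4H-chromen-4-one A1 and [4-methoxy-2,6-bis(methoxymethoxy)phenyl]boronic acid A2 are coupled under palladium catalysis. The MOM groups are removed to give 7-hydroxy-3-(2,6-dihydroxy-4-methoxyphenyl)-4H-chromen-4-one A3, and A3 is C-prenylated.
- Turned down, coupling: A2 is a 2,6-dialkoxyarylboronic acid. Transmetalation at a di-ortho-substituted carbon is slow, while ipso-protonation of that electron-rich carbon is fast.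
- Turned down, prenylation: the prenyl group must follow the acidic MOM removal, so it has to be put onto triphenol A3. There O- and C-alkylation, ring A (C6, C8) and double alkylation at the equivalent C3'/C5' all compete. A Claisen detour repairs this only at the cost of about three more steps.
- Both hard features of the target are left to the least reliable steps.

**Alternative 2:** (biomimetic) form the C3–C1' bond by the 1,2-aryl shift of isoflavone biosynthesis.
- Forward: chalcone (E)-1-[2-hydroxy-4-(methoxymethoxy)phenyl]-3-[4-methoxy-2,6-bis(methoxymethoxy)phenyl]prop-2-en-1-one A4 is oxidised with Tl(NO3)3 (trivalent thallium) in methanol. Ring B migrates from C2 to C3 and gives acetal 1-[2-hydroxy-4-(methoxymethoxy)phenyl]-3,3-dimethoxy-2-[4-methoxy-2,6-bis(methoxymethoxy)phenyl]propan-1-one A5. Acid closes ring C and gives A3.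
- Turned down: the electron-rich ring B migrates well, but the oxidant (trivalent thallium or PhI(OAc)2-type reagents) attacks a trisubstituted alkene faster than the enone. The prenyl group must therefore come afterwards, and the route ends at A3 with the same unsolved prenylation as Alternative 1.
- It also needs a stoichiometric toxic metal and more steps to A3 than the coupling.

**Alternative 3:** (deoxybenzoin route) cut C4–C4a and the C2 unit.
- Forward: Friedel–Crafts or Houben–Hoesch acylation of resorcinol A8 with [2,6-dihydroxy-4-methoxy-3-(3-methylbut-2-en-1-yl)phenyl]acetic acid A6 gives deoxybenzoin 1-(2,4-dihydroxyphenyl)-2-[2,6-dihydroxy-4-methoxy-3-(3-methylbut-2-en-1-yl)phenyl]ethan-1-one A7. A one-carbon unit (DMF, BF3·OEt2, MsCl) then closes ring C.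
- Turned down: both key operations need strong Lewis or Brønsted acid, which cyclises the ortho-prenylphenol to a chroman.
- A6 lactonises through its ortho hydroxyl to a benzofuran-2(3H)-one and still needs a regiocontrolled prenylation.
- Protecting four phenols to avoid this adds steps and removes the activation that the acylation relies on.

Key step: step 9

Remark: the target has no stereocentre; 14, 16 and 18 are racemic and their stereocentre is lost on aromatisation; 1, 9 and 11 are taken as commercial.

## Steps

Step 1
Reactants: 1 2,4-dihydroxyacetophenone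
Product: 2 7-hydroxy-4-oxo-4H-chromene-3-carbaldehyde
Conditions: POCl3, DMF, 0 °C to 50 °C; then ice-water
Reagents that add atoms: N,N-dimethylformamide CN(C)C=O; water O
Why: Vilsmeier–Haack reaction of an ortho-hydroxyacetophenone: the methyl ketone is formylated twice, the phenol closes onto the first iminium carbon (C2) and hydrolysis frees the 3-formyl group; a formate formed at O7 is cleaved in the aqueous work-up.

Step 2
Reactants: 2 7-hydroxy-4-oxo-4H-chromene-3-carbaldehyde
Product: 3 4-oxo-7-[(triisopropylsilyl)oxy]-4H-chromene-3-carbaldehyde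
Conditions: TIPSOTf, 2,6-lutidine, CH2Cl2, 0 °C to 20 °C
Reagents that add atoms: triisopropylsilyl triflate CC(C)[Si](C(C)C)(C(C)C)OS(=O)(=O)C(F)(F)F
Why: Phenol silylation with a silyl triflate and a hindered base that cannot add to C2 of the 3-formylchromone; the bulky aryl silyl ether should survive all later steps and leave with fluoride at the end.

Step 3
Reactants: 3 4-oxo-7-[(triisopropylsilyl)oxy]-4H-chromene-3-carbaldehyde
Product: 4 4-oxo-7-[(triisopropylsilyl)oxy]-4H-chromene-3-carboxylic acid
Conditions: NaClO2, NaH2PO4, 2-methylbut-2-ene, t-BuOH–THF–H2O, 0 °C to 20 °C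
Reagents that add atoms: sodium chlorite [Na+].[O-]Cl=O
Why: Pinnick oxidation, selective for the aldehyde; the buffered medium spares the aryl silyl ether and the chromone, and the alkene scavenger removes hypochlorous acid.

Step 4
Reactants: 4 4-oxo-7-[(triisopropylsilyl)oxy]-4H-chromene-3-carboxylic acid
Product: 6 3-(2-diazoacetyl)-7-[(triisopropylsilyl)oxy]-4H-chromen-4-one, via acid chloride 5 (not isolated)
Conditions: (COCl)2, DMF (cat.), CH2Cl2, 0 °C to 20 °C; evaporation; Me3SiCHN2, THF–MeCN, 0 °C
Reagents that add atoms: (trimethylsilyl)diazomethane C[Si](C)(C)C=[N+]=[N-]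
Why: First stage of an Arndt–Eistert sequence: the acid chloride acylates the diazo carbon and chloride removes the silyl group from the diazonium intermediate; acylation at 0 °C should be much faster than dipolar cycloaddition to C2=C3.

Step 5
Reactants: 6 3-(2-diazoacetyl)-7-[(triisopropylsilyl)oxy]-4H-chromen-4-one
Product: 7 3-[2-diazo-2-(triisopropylsilyl)acetyl]-7-[(triisopropylsilyl)oxy]-4H-chromen-4-one
Conditions: TIPSOTf, i-Pr2NEt, Et2O, 0 °C to 20 °C
Reagents that add atoms: triisopropylsilyl triflate CC(C)[Si](C(C)C)(C(C)C)OS(=O)(=O)C(F)(F)F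
Why: Electrophilic C-silylation of a diazomethyl ketone with a silyl triflate and a hindered amine, the known preparation of (1-diazo-2-oxoalkyl)silanes; no strong base touches the chromone.

Step 6
Reactants: 7 3-[2-diazo-2-(triisopropylsilyl)acetyl]-7-[(triisopropylsilyl)oxy]-4H-chromen-4-one
Product: 8 7-[(triisopropylsilyl)oxy]-3-{[(triisopropylsilyl)oxy]ethynyl}-4H-chromen-4-one
Conditions: Rh2(O2CC3F7)4 (1 mol%), toluene, 20 °C
Reagents that add atoms: none
Why: Catalysed loss of N2 gives an acyl(silyl)carbenoid; a 1,3-shift of silicon from carbon to the carbonyl oxygen gives a siloxy-substituted alkylidene carbene, whose 1,2-shift gives the siloxyalkyne. This is the known route from α-silyl α-diazo aryl ketones to 1-aryl-2-siloxyalkynes and is used here because it is neutral.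

Step 7
Reactants: 9 2-chloro-1,1-dimethoxyethane
Product: 10 methoxyethyne
Conditions: NaNH2 (3 equiv), liquid NH3, −33 °C; then cold aqueous NaCl; distilled into a cold trap, kept as a cold Et2O solution
Reagents that add atoms: none
Why: Double elimination (HCl, then methanol) with sodium amide gives sodium methoxyacetylide, which water protonates; the same elimination is the standard preparation of alkoxyacetylenes from chloroacetaldehyde acetals.

Step 8
Reactants: 11 5-methylhex-4-enoic acid; 10 methoxyethyne
Product: 14 3-methoxy-4-(3-methylbut-2-en-1-yl)cyclobut-2-en-1-one (racemic), via acid chloride 12 (not isolated), via prenylketene 13 (not isolated)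
Conditions: 1-chloro-N,N,2-trimethylprop-1-en-1-amine, CH2Cl2, 0 °C to 20 °C; then added slowly to 10 (3 equiv), Et3N, Et2O, 0 °C to 20 °C
Reagents that add atoms: none
Why: The chloroenamine gives the acid chloride without free HCl, so the trisubstituted alkene is not hydrochlorinated, and triethylamine then forms aldoketene 13 in the presence of excess ynol ether. In the ketene–alkyne [2+2] cycloaddition the ketene carbonyl carbon bonds to the nucleophilic CH of 10 and the ketene α-carbon to the methoxy carbon, which puts the prenyl group at C4 and the methoxy group at C3; the new stereocentre is racemic and disappears later.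

Step 9
Reactants: 8 7-[(triisopropylsilyl)oxy]-3-{[(triisopropylsilyl)oxy]ethynyl}-4H-chromen-4-one; 14 3-methoxy-4-(3-methylbut-2-en-1-yl)cyclobut-2-en-1-one
Product: 19 3-{2-hydroxy-4-methoxy-3-(3-methylbut-2-en-1-yl)-6-[(triisopropylsilyl)oxy]phenyl}-7-[(triisopropylsilyl)oxy]-4H-chromen-4-one, via vinylketene 15 (not isolated), via cyclobutenone adduct 16 (not isolated), via dienylketene 17 (not isolated), via cyclohexadienone 18 (not isolated)
Conditions: 14 (1.5 equiv, in portions), toluene (0.4 M), 80 °C then 110 °C, sealed base-washed tube, argon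
Reagents that add atoms: none
Why: Danheiser benzannulation. Heat opens 14 by a conrotatory 4π electrocyclic reaction to vinylketene 15, the prenyl-bearing carbon turning outward, which also keeps the ketene away from the prenyl alkene. The ketene C=C bond of 15 then adds to the electron-rich triple bond of 8 in a thermal [2+2] cycloaddition that closes the four-membered ring of 16: the electrophilic ketene carbonyl carbon bonds to the alkyne carbon β to oxygen (the one carrying the chromone) and the ketene α-carbon to the siloxy carbon. A second 4π opening gives dienylketene 17, and a 6π electrocyclic (disrotatory) closure between the ketene carbon and the prenyl-bearing terminus forms the six-membered ring B as dienone 18, which tautomerises to phenol 19. The closest known reaction type is the thermal union of 3-alkoxycyclobutenones with trialkylsiloxyalkynes, which gives 2-substituted 5-alkoxyresorcinol monosilyl ethers. No stereocentre is formed that persists. The selectivity needed is regiochemical and is fixed by the polarity of ketene and ynol ether: C1' ends between the new hydroxyl (C2') and the siloxy group (C6'), the prenyl group next to the free hydroxyl and the methoxy group para to C1'. Chemoselectivity rests on the siloxyalkyne being far more reactive towards ketenes than the chromone C2=C3 bond or the prenyl alkene, and on the crowded new phenol being slow to trap 15.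

Step 10
Reactants: 19 3-{2-hydroxy-4-methoxy-3-(3-methylbut-2-en-1-yl)-6-[(triisopropylsilyl)oxy]phenyl}-7-[(triisopropylsilyl)oxy]-4H-chromen-4-one
Product: 20 7-hydroxy-3-[2,6-dihydroxy-4-methoxy-3-(3-methylbut-2-en-1-yl)phenyl]-4H-chromen-4-one
Conditions: Bu4NF (2.5 equiv), AcOH (3 equiv), THF, 0 °C
Reagents that add atoms: none
Why: Fluoride cleaves both aryl silyl ethers; acetic acid protonates each phenoxide as it forms, which should prevent addition of the 2'- or 6'-phenoxide to C2, and the medium is not acidic enough to cyclise the ortho-prenylphenol.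

## Compound list

1 | 2,4-dihydroxyacetophenone | CC(=O)c1ccc(O)cc1O | starting material
2 | 7-hydroxy-4-oxo-4H-chromene-3-carbaldehyde | O=Cc1coc2cc(O)ccc2c1=O | intermediate
3 | 4-oxo-7-[(triisopropylsilyl)oxy]-4H-chromene-3-carbaldehyde | O=Cc1coc2cc(O[Si](C(C)C)(C(C)C)C(C)C)ccc2c1=O | intermediate
4 | 4-oxo-7-[(triisopropylsilyl)oxy]-4H-chromene-3-carboxylic acid | OC(=O)c1coc2cc(O[Si](C(C)C)(C(C)C)C(C)C)ccc2c1=O | intermediate
5 | 4-oxo-7-[(triisopropylsilyl)oxy]-4H-chromene-3-carbonyl chloride | ClC(=O)c1coc2cc(O[Si](C(C)C)(C(C)C)C(C)C)ccc2c1=O | intermediate (not isolated)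
6 | 3-(2-diazoacetyl)-7-[(triisopropylsilyl)oxy]-4H-chromen-4-one | [N-]=[N+]=CC(=O)c1coc2cc(O[Si](C(C)C)(C(C)C)C(C)C)ccc2c1=O | intermediate
7 | 3-[2-diazo-2-(triisopropylsilyl)acetyl]-7-[(triisopropylsilyl)oxy]-4H-chromen-4-one | [N-]=[N+]=C(C(=O)c1coc2cc(O[Si](C(C)C)(C(C)C)C(C)C)ccc2c1=O)[Si](C(C)C)(C(C)C)C(C)C | intermediate
8 | 7-[(triisopropylsilyl)oxy]-3-{[(triisopropylsilyl)oxy]ethynyl}-4H-chromen-4-one | CC(C)[Si](C(C)C)(C(C)C)OC#Cc1coc2cc(O[Si](C(C)C)(C(C)C)C(C)C)ccc2c1=O | intermediate
9 | 2-chloro-1,1-dimethoxyethane | COC(CCl)OC | starting material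
10 | methoxyethyne | COC#C | intermediate
11 | 5-methylhex-4-enoic acid | CC(C)=CCCC(=O)O | starting material
12 | 5-methylhex-4-enoyl chloride | CC(C)=CCCC(=O)Cl | intermediate (not isolated)
13 | 5-methylhexa-1,4-dien-1-one (prenylketene) | CC(C)=CCC=C=O | intermediate (not isolated)
14 | 3-methoxy-4-(3-methylbut-2-en-1-yl)cyclobut-2-en-1-one (racemic) | COC1=CC(=O)C1CC=C(C)C | intermediate
15 | (3Z)-3-methoxy-7-methylocta-1,3,6-trien-1-one | O=C=C/C(OC)=C/CC=C(C)C | intermediate (not isolated)
16 | 4-[(1Z)-1-methoxy-5-methylhexa-1,4-dien-1-yl]-2-{4-oxo-7-[(triisopropylsilyl)oxy]-4H-chromen-3-yl}-3-[(triisopropylsilyl)oxy]cyclobut-2-en-1-one (racemic) | O=C1C(c2coc3cc(O[Si](C(C)C)(C(C)C)C(C)C)ccc3c2=O)=C(O[Si](C(C)C)(C(C)C)C(C)C)C1/C(OC)=C/CC=C(C)C | intermediate (not isolated)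
17 | (3E,5Z)-5-methoxy-9-methyl-2-{4-oxo-7-[(triisopropylsilyl)oxy]-4H-chromen-3-yl}-3-[(triisopropylsilyl)oxy]deca-1,3,5,8-tetraen-1-one | O=C=C(c1coc2cc(O[Si](C(C)C)(C(C)C)C(C)C)ccc2c1=O)/C(O[Si](C(C)C)(C(C)C)C(C)C)=C\C(OC)=C\CC=C(C)C | intermediate (not isolated)
18 | 5-methoxy-6-(3-methylbut-2-en-1-yl)-2-{4-oxo-7-[(triisopropylsilyl)oxy]-4H-chromen-3-yl}-3-[(triisopropylsilyl)oxy]cyclohexa-2,4-dien-1-one (racemic) | O=C1C(c2coc3cc(O[Si](C(C)C)(C(C)C)C(C)C)ccc3c2=O)=C(O[Si](C(C)C)(C(C)C)C(C)C)C=C(OC)C1CC=C(C)C | intermediate (not isolated)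
19 | 3-{2-hydroxy-4-methoxy-3-(3-methylbut-2-en-1-yl)-6-[(triisopropylsilyl)oxy]phenyl}-7-[(triisopropylsilyl)oxy]-4H-chromen-4-one | COc1cc(O[Si](C(C)C)(C(C)C)C(C)C)c(-c2coc3cc(O[Si](C(C)C)(C(C)C)C(C)C)ccc3c2=O)c(O)c1CC=C(C)C | intermediate
20 | 7-hydroxy-3-[2,6-dihydroxy-4-methoxy-3-(3-methylbut-2-en-1-yl)phenyl]-4H-chromen-4-one | COc1cc(O)c(-c2coc3cc(O)ccc3c2=O)c(O)c1CC=C(C)C | target

## Step count and least certain steps

Total step count: 10. Longest linear sequence: 8 steps (steps 1 to 6, 9 and 10); steps 7 and 8 form the second branch.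

**Step 9 (key step).**
- What may go wrong: vinylketene 15 may be lost to dimerisation or to acylation of the new phenol before it meets 8. Alkyne 8 may suffer a thermal 1,3-silyl shift to a silylketene. The cascade may stall at 16 if its ring opening needs more heat than 8 tolerates.
- Fallback (known chemistry; sets out from 1, comes back at 20): ring B is taken from a ready-made phloroglucinol and joined by cross-coupling. Silylation of 1 (TIPSCl, imidazole) gives 1-{2-hydroxy-4-[(triisopropylsilyl)oxy]phenyl}ethan-1-one F1. Condensation with DMF dimethyl acetal gives (E)-3-(dimethylamino)-1-{2-hydroxy-4-[(triisopropylsilyl)oxy]phenyl}prop-2-en-1-one F2, and iodine closes it to 3-iodo-7-[(triisopropylsilyl)oxy]-4H-chromen-4-one F3. 1-Methoxy-3,5-bis(methoxymethoxy)benzene F4 is lithiated between its two MOM ethers (n-BuLi) and borylated (i-PrOBpin) to 2-[4-methoxy-2,6-bis(methoxymethoxy)phenyl]-4,4,5,5-tetramethyl-1,3,2-dioxaborolane F5. Suzuki–Miyaura coupling of F3 and F5 (Pd(OAc)2, SPhos, K3PO4, toluene–water) gives 3-[4-methoxy-2,6-bis(methoxymethoxy)phenyl]-7-[(triisopropylsilyl)oxy]-4H-chromen-4-one F6. The MOM groups are removed while no prenyl group is present (HCl, MeOH, 0 °C) to give 3-(2,6-dihydroxy-4-methoxyphenyl)-7-[(triisopropylsilyl)oxy]-4H-chromen-4-one F7. Mono-O-alkylation (2-methylbut-3-en-2-yl methyl carbonate, Pd(PPh3)4) gives 3-{2-hydroxy-4-methoxy-6-[(2-methylbut-3-en-2-yl)oxy]phenyl}-7-[(triisopropylsilyl)oxy]-4H-chromen-4-one F8. An aromatic Claisen rearrangement (toluene, 110 °C) moves the C5 unit to the neighbouring ring carbon as a prenyl group and gives 3-[2,6-dihydroxy-4-methoxy-3-(3-methylbut-2-en-1-yl)phenyl]-7-[(triisopropylsilyl)oxy]-4H-chromen-4-one F9. Because C3' and C5' of F7 are equivalent, only one C-prenyl isomer can form. Desilylation as in step 10 gives 20.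

**Step 6 (and step 4 before it).**
- What may go wrong: the carbenoid may be diverted from the 1,3-silyl shift, either by Wolff rearrangement to a silylketene or by capture through the neighbouring C4 carbonyl oxygen. In step 4, dipolar cycloaddition of the diazo reagent to the activated C2=C3 bond may compete with acylation.
- Fallback (known chemistry; sets out from 1, comes back at 20): the siloxyalkyne is replaced by an alkyl ynol ether made by cross-coupling. 2-(Trimethylsilyl)ethanol is converted (KH, trichloroethene) into (E)-[2-(1,2-dichloroethenyloxy)ethyl]trimethylsilane F10. n-BuLi and then ZnBr2 turn F10 into bromo{[2-(trimethylsilyl)ethoxy]ethynyl}zinc F11. Negishi coupling of F11 with iodide F3 (made from 1 as in the fallback above) under Pd(PPh3)4 gives 7-[(triisopropylsilyl)oxy]-3-{[2-(trimethylsilyl)ethoxy]ethynyl}-4H-chromen-4-one F12. Benzannulation of F12 with 14 at 80 °C, below the temperature at which primary alkyl ynol ethers fragment, gives 3-{2-hydroxy-4-methoxy-3-(3-methylbut-2-en-1-yl)-6-[2-(trimethylsilyl)ethoxy]phenyl}-7-[(triisopropylsilyl)oxy]-4H-chromen-4-one F13. Fluoride (CsF, DMF, then buffered work-up) removes the 2-(trimethylsilyl)ethyl and silyl groups and gives 20.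

**Step 8.**
- What may go wrong: dimerisation of aldoketene 13, promoted by the ammonium salt, may outrun its cycloaddition, and the volatile alkyne 10 may be lost from the mixture.
- Fallback (known chemistry; sets out from 10, comes back at 14): the ketene is generated without base. 4-Methylpent-3-enoic acid F14 is converted into 4-methylpent-3-enoyl chloride F15 and, with diazomethane, into 1-diazo-5-methylhex-4-en-2-one F16. Irradiation of F16 in the presence of excess 10 at −20 °C triggers a Wolff rearrangement to the same ketene 13, at low stationary concentration and free of salts, and 13 adds to 10 to give 14.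

**Step 10.**
- What may go wrong: a phenoxide next to C1' may attack C2 and isomerise the product to a 3-aroylbenzofuran, or cleavage of the crowded 6'-silyl ether may be incomplete while the 7-silyl ether is already gone.
- Fallback (known chemistry; sets out from 19, comes back at 20): each phenoxide is trapped as it forms. Desilylation in the presence of acetic anhydride (Bu4NF, Ac2O, THF) gives 3-[2,6-diacetoxy-4-methoxy-3-(3-methylbut-2-en-1-yl)phenyl]-4-oxo-4H-chromen-7-yl acetate F17. F17 is purified and deacetylated under neutral conditions (NH4OAc, aqueous MeOH) to 20.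

## Further compounds

F1 | step 9 | 1-{2-hydroxy-4-[(triisopropylsilyl)oxy]phenyl}ethan-1-one | CC(=O)c1ccc(O[Si](C(C)C)(C(C)C)C(C)C)cc1O
F2 | step 9 | (E)-3-(dimethylamino)-1-{2-hydroxy-4-[(triisopropylsilyl)oxy]phenyl}prop-2-en-1-one | CN(C)/C=C/C(=O)c1ccc(O[Si](C(C)C)(C(C)C)C(C)C)cc1O
F3 | step 9 | 3-iodo-7-[(triisopropylsilyl)oxy]-4H-chromen-4-one | O=c1c(I)coc2cc(O[Si](C(C)C)(C(C)C)C(C)C)ccc12
F4 | step 9 | 1-methoxy-3,5-bis(methoxymethoxy)benzene | COCOc1cc(OC)cc(OCOC)c1
F5 | step 9 | 2-[4-methoxy-2,6-bis(methoxymethoxy)phenyl]-4,4,5,5-tetramethyl-1,3,2-dioxaborolane | COCOc1cc(OC)cc(OCOC)c1B1OC(C)(C)C(C)(C)O1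
F6 | step 9 | 3-[4-methoxy-2,6-bis(methoxymethoxy)phenyl]-7-[(triisopropylsilyl)oxy]-4H-chromen-4-one | COCOc1cc(OC)cc(OCOC)c1-c1coc2cc(O[Si](C(C)C)(C(C)C)C(C)C)ccc2c1=O
F7 | step 9 | 3-(2,6-dihydroxy-4-methoxyphenyl)-7-[(triisopropylsilyl)oxy]-4H-chromen-4-one | COc1cc(O)c(-c2coc3cc(O[Si](C(C)C)(C(C)C)C(C)C)ccc3c2=O)c(O)c1
F8 | step 9 | 3-{2-hydroxy-4-methoxy-6-[(2-methylbut-3-en-2-yl)oxy]phenyl}-7-[(triisopropylsilyl)oxy]-4H-chromen-4-one | COc1cc(O)c(-c2coc3cc(O[Si](C(C)C)(C(C)C)C(C)C)ccc3c2=O)c(OC(C)(C)C=C)c1
F9 | step 9 | 3-[2,6-dihydroxy-4-methoxy-3-(3-methylbut-2-en-1-yl)phenyl]-7-[(triisopropylsilyl)oxy]-4H-chromen-4-one | COc1cc(O)c(-c2coc3cc(O[Si](C(C)C)(C(C)C)C(C)C)ccc3c2=O)c(O)c1CC=C(C)C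
F10 | step 6 | (E)-[2-(1,2-dichloroethenyloxy)ethyl]trimethylsilane | C[Si](C)(C)CCO/C(Cl)=C\Cl
F11 | step 6 | bromo{[2-(trimethylsilyl)ethoxy]ethynyl}zinc | C[Si](C)(C)CCOC#C[Zn]Br
F12 | step 6 | 7-[(triisopropylsilyl)oxy]-3-{[2-(trimethylsilyl)ethoxy]ethynyl}-4H-chromen-4-one | C[Si](C)(C)CCOC#Cc1coc2cc(O[Si](C(C)C)(C(C)C)C(C)C)ccc2c1=O
F13 | step 6 | 3-{2-hydroxy-4-methoxy-3-(3-methylbut-2-en-1-yl)-6-[2-(trimethylsilyl)ethoxy]phenyl}-7-[(triisopropylsilyl)oxy]-4H-chromen-4-one | COc1cc(OCC[Si](C)(C)C)c(-c2coc3cc(O[Si](C(C)C)(C(C)C)C(C)C)ccc3c2=O)c(O)c1CC=C(C)C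
F14 | step 8 | 4-methylpent-3-enoic acid | CC(C)=CCC(=O)O
F15 | step 8 | 4-methylpent-3-enoyl chloride | CC(C)=CCC(=O)Cl
F16 | step 8 | 1-diazo-5-methylhex-4-en-2-one | [N-]=[N+]=CC(=O)CC=C(C)C
F17 | step 10 | 3-[2,6-diacetoxy-4-methoxy-3-(3-methylbut-2-en-1-yl)phenyl]-4-oxo-4H-chromen-7-yl acetate | COc1cc(OC(C)=O)c(-c2coc3cc(OC(C)=O)ccc3c2=O)c(OC(C)=O)c1CC=C(C)C
A1 | alternative 1 | 3-iodo-7-(methoxymethoxy)-4H-chromen-4-one | COCOc1ccc2c(c1)occ(I)c2=O
A2 | alternative 1 | [4-methoxy-2,6-bis(methoxymethoxy)phenyl]boronic acid | COCOc1cc(OC)cc(OCOC)c1B(O)O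
A3 | alternative 1 | 7-hydroxy-3-(2,6-dihydroxy-4-methoxyphenyl)-4H-chromen-4-one | COc1cc(O)c(-c2coc3cc(O)ccc3c2=O)c(O)c1
A4 | alternative 2 | (E)-1-[2-hydroxy-4-(methoxymethoxy)phenyl]-3-[4-methoxy-2,6-bis(methoxymethoxy)phenyl]prop-2-en-1-one | COCOc1ccc(C(=O)/C=C/c2c(OCOC)cc(OC)cc2OCOC)c(O)c1
A5 | alternative 2 | 1-[2-hydroxy-4-(methoxymethoxy)phenyl]-3,3-dimethoxy-2-[4-methoxy-2,6-bis(methoxymethoxy)phenyl]propan-1-one (racemic) | COCOc1ccc(C(=O)C(C(OC)OC)c2c(OCOC)cc(OC)cc2OCOC)c(O)c1
A6 | alternative 3 | [2,6-dihydroxy-4-methoxy-3-(3-methylbut-2-en-1-yl)phenyl]acetic acid | COc1cc(O)c(CC(=O)O)c(O)c1CC=C(C)C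
A7 | alternative 3 | 1-(2,4-dihydroxyphenyl)-2-[2,6-dihydroxy-4-methoxy-3-(3-methylbut-2-en-1-yl)phenyl]ethan-1-one | COc1cc(O)c(CC(=O)c2ccc(O)cc2O)c(O)c1CC=C(C)C
A8 | alternative 3 | resorcinol | Oc1cccc(O)c1
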